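Numbering: C1 is the quaternary carbon bearing one CH3 and the oxymethyl C15; C2–C3–C8–C7 is the cyclobutane; C4 is the ketone and C5=C6 the alkene with CH3 on C6; C8 carries CH3; C9 (senecioate), C10 and C11 (acetate) close the seven-membered ring back to C1.
Enabling feature: C1–C11 with the methyls on C1, C6 and C8 form one unbroken head-to-tail farnesyl chain, folded into the cyclobutane C2–C3–C8–C7, the cyclohexene C2–C3–C4–C5–C6–C7 and the cycloheptane C1–C2–C3–C8–C9–C10–C11, so one cyclase can build the whole tricycle.
Retrosynthesis: cut the three ester C–O bonds (C11 acetate, C15 angelate, C9 senecioate), then the C–O bonds at C15, C9, C11 and C4 (C–H oxidations), then C7–C8, C2–C3 and C1–C2, which leads to (2E,6E)-farnesyl diphosphate.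
Forward: farnesol is turned into its diphosphate; the cyclase closes the eleven-membered ring (C1–C2), then the six- and seven-membered rings together (C2–C3), then the cyclobutane (C7–C8).
Oxygen follows in the order C4 (allylic oxidation), C11 (P450), C9 (desaturation, conjugate borylation), C15 (hydroxyl-directed C–H silylation); the senecioate arrives through an Evans–Tishchenko reduction, the angelate and the acetate by acylation.
Stereochemistry: C2, C3, C7 and C8 come from the enzyme; C9 from a chiral copper catalyst; C11 from C9 (intramolecular hydride delivery, anti); C1 from C11 (five-membered oxasilolane onto the trans methyl).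

Key step: step 3

Assumption: a recombinant α-longipinene synthase is available that releases the (1R,2S,7R,8R) enantiomer of α-longipinene (the configuration the target requires); a conifer enzyme is expected to do so, otherwise a homologue or variant of the opposite fold must be chosen.
Remark on names: the two sides of the C9–C10–C11–C1 bridge are called the C3 face and the C7 face after the cyclobutane carbon they look at. In the target, O9 and C15 lie on the C3 face, O11 and the C1 methyl on the C7 face. Senecioate is 3-methylbut-2-enoate and angelate is (Z)-2-methylbut-2-enoate.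

Step 1
Reactants: 1 (2E,6E)-farnesol
Product: 2 (2E,6E)-farnesyl chloride
Conditions: NCS, Me2S, CH2Cl2, −40 to 0 °C
Reagents that add atoms: N-chlorosuccinimide, O=C1CCC(=O)N1Cl
Why: Corey–Kim chlorination, in which chloride displaces the alkoxysulfonium group at the primary allylic carbon by SN2, so neither the position nor the geometry of the allylic double bond should change.

Step 2
Reactants: 2 (2E,6E)-farnesyl chloride
Product: 3 (2E,6E)-farnesyl diphosphate (handled as the ammonium salt, drawn as the free acid)
Conditions: (Bu4N)3HP2O7, MeCN, rt; cation exchange (NH4+ form), NH4HCO3 (25 mM)/i-PrOH; cellulose chromatography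
Reagents that add atoms: tris(tetrabutylammonium) hydrogen diphosphate, CCCC[N+](CCCC)(CCCC)CCCC.CCCC[N+](CCCC)(CCCC)CCCC.CCCC[N+](CCCC)(CCCC)CCCC.OP(=O)([O-])OP(=O)([O-])[O-]
Why: SN2 displacement of the primary allylic chloride by the diphosphate anion in a dipolar aprotic solvent is the standard entry to prenyl diphosphates, and ion exchange gives the water-soluble salt that the enzyme accepts.

Step 3
Reactants: 3 (2E,6E)-farnesyl diphosphate
Product: 4 α-longipinene, (1R,2S,7R,8R)-2,6,6,9-tetramethyltricyclo[5.4.0.0^2,8]undec-9-ene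
Conditions: recombinant α-longipinene synthase, MgCl2 (10 mM), HEPES buffer pH 7.5, dithiothreitol, 30 °C, pentane overlay
Reagents that add atoms: none
Why: Terpene-cyclase cation cascade (the native reaction of α-longipinene synthases, mechanistically a cation–alkene polycyclisation): MgCl2-assisted ionisation of the diphosphate, with return to the tertiary allylic ion pair so that the C7–C6 unit can turn cisoid, lets C1 of the distal C11=C1 alkene bond to C2, a 1,3-hydride shift from C2 to C11 then moves the charge into the C2–C7–C6 allyl system, C3 of the C3=C8 alkene adds to C2, C7 traps the tertiary C8 cation and loss of a proton from C5 leaves the C5=C6 alkene. The first closure is an 11-endo macrocyclisation with respect to the attacking alkene; the C2–C3 bond is a transannular closure, 6-exo with respect to the C3=C8 alkene for the ring C2–C3–C4–C5–C6–C7, which in the same event creates the seven-membered ring C1–C2–C3–C8–C9–C10–C11; the C7–C8 bond is a 4-exo closure that completes the cyclobutane C2–C3–C8–C7. The substrate is achiral, so all four stereocentres (C2 and C3 in the second closure, C8 and C7 in the third) are dictated by the chain fold that the active-site contour enforces. The step needs 1,11- rather than 1,10-closure at the start and the cyclobutane exit rather than himachalene- or longifolene-type exits at the end; the substrate secures only that the cations at C8 and C6 are tertiary (methyl groups) and that the chain is E,E, the rest is the selectivity of the enzyme. Co-formed sesquiterpenes are expected and are to be removed on AgNO3-impregnated silica.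

Step 4
Reactants: 4 α-longipinene
Product: 5 longipin-5-en-4-one
Conditions: CrO3 (5 mol %), t-BuOOH (70 % aq.), CH2Cl2, rt
Reagents that add atoms: tert-butyl hydroperoxide, CC(C)(C)OO
Why: Chromium-catalysed allylic oxidation with t-BuOOH, the reaction that turns α-pinene into verbenone, should attack the only secondary allylic position, C4, because C7 is a cyclobutane bridgehead and the C6 methyl is primary; no stereocentre is formed.

Step 5
Reactants: 5 longipin-5-en-4-one
Product: 6 11-hydroxylongipin-5-en-4-one (drawn with OH on the C7 face)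
Conditions: cytochrome P450 BM3 (CYP102A1) variant from a screened library, NADP+ (cat.), glucose, glucose dehydrogenase, air, K2HPO4/KH2PO4 buffer pH 8.0, 2 % DMSO, 25 °C
Reagents that add atoms: dioxygen, O=O
Why: Cytochrome P450 hydroxylation (hydrogen abstraction by the oxo-iron haem, then oxygen rebound) of unactivated ring methylenes is established for sesquiterpenoid ketones, the enone switches off C5=C6 and its neighbours so that the remote bridge is oxidised, and site (C11) and face are imposed by the chosen variant, the C11 configuration being of no consequence because step 6 removes it.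

Step 6
Reactants: 6 11-hydroxylongipin-5-en-4-one
Product: 8 longipina-5,9-diene-4,11-dione, via longipin-5-ene-4,11-dione 7 (not isolated)
Conditions: IBX (3.5 equiv), DMSO, 25 °C then 80 °C
Reagents that add atoms: none
Why: IBX first oxidises the alcohol and then dehydrogenates the ketone through its enol (IBX desaturation, well tried on 4,4-dimethyl-3-oxo terpenoids), and since C1 is quaternary the new double bond can only be C9=C10, while the C4 enone has no enolisable α′ hydrogen.

Step 7
Reactants: 8 longipina-5,9-diene-4,11-dione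
Product: 10 9-hydroxylongipin-5-ene-4,11-dione (OH on the C3 face), via C9 pinacol boronate 9 (not isolated)
Conditions: CuCl (5 mol %), (R,R)-QuinoxP* (6 mol %), NaOt-Bu (10 mol %), B2pin2, MeOH, THF, 0 °C to rt; then NaBO3·4H2O, THF/H2O, rt
Reagents that add atoms: bis(pinacolato)diboron, CC1(C)OB(OC1(C)C)B1OC(C)(C)C(C)(C)O1 (boron of 9); sodium perborate tetrahydrate, [Na+].[O-]B1OO1.O.O.O.O (oxygen on C9 of 10)
Why: Copper–boryl conjugate addition (β-borylation) followed by stereoretentive perborate oxidation; the C9=C10–C11=O enone with its β-hydrogen reacts far faster than the β,β-disubstituted C5=C6–C4=O enone, and because the two faces of the bridge differ only through the distant C4 carbonyl and C6 methyl, the chiral bisphosphine rather than the substrate sets C9 (its antipode is used should a trial show boron entering from the C7 face).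

Step 8
Reactants: 10 9-hydroxylongipin-5-ene-4,11-dione and 11 3-methylbut-2-enal
Product: 12 11-hydroxy-4-oxolongipin-5-en-9-yl 3-methylbut-2-enoate (O9 on the C3 face, O11 on the C7 face)
Conditions: SmI2 (20 mol %), 11 (6 equiv), THF, −10 °C
Reagents that add atoms: 3-methylbut-2-enal 11, CC(C)=CC=O
Why: Evans–Tishchenko reduction, in which the samarium-bound hemiacetal formed from the C9 hydroxyl and the aldehyde passes its hydride to the C11 carbonyl through a six-membered transition state on the C3 face, so that O11 ends up on the C7 face, anti to O9, and the aldehyde remains on O9 as the 3-methylbut-2-enoate, while the C4 enone, which has no β-hydroxyl, is not touched.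

Step 9
Reactants: 12 11-hydroxy-4-oxolongipin-5-en-9-yl 3-methylbut-2-enoate
Product: 13 4,11-dihydroxylongipin-5-en-9-yl 3-methylbut-2-enoate (4-OH expected on the side of the C8 methyl)
Conditions: NaBH4, CeCl3·7H2O, MeOH, −40 °C
Reagents that add atoms: none
Why: Luche 1,2-reduction masks the enone, which would not survive the iridium hydride/silane and alkaline peroxide of step 10; hydride should enter from the open C2 side as in the reduction of verbenone, the C4 configuration is irrelevant because step 11 removes it, and the conjugated ester is inert to NaBH4 at this temperature.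

Step 10
Reactants: 13 4,11-dihydroxylongipin-5-en-9-yl 3-methylbut-2-enoate
Product: 16 4,11,15-trihydroxylongipin-5-en-9-yl 3-methylbut-2-enoate, via bis(diethylsilyl) ether 14 (not isolated), via oxasilolane 15 (not isolated)
Conditions: [Ir(cod)OMe]2 (0.5 mol %), Et2SiH2, THF, rt; evaporate; [Ir(cod)OMe]2 (2 mol %), 3,4,7,8-Me4phen (5 mol %), norbornene, THF, 100 °C; then H2O2 (30 %), KHCO3, MeOH/THF, 50 °C
Reagents that add atoms: diethylsilane, CC[SiH2]CC (silicon of 14 and 15); hydrogen peroxide, OO (oxygen on C15 of 16)
Why: Hydroxyl-directed iridium-catalysed γ-C–H silylation and Tamao–Fleming oxidation, as used to oxidise one methyl of 4,4-dimethyl-3-hydroxy terpenoids: only the silyl ether on O11 has methyl C–H bonds three carbons away, the one on O4 has none and stays idle, and closure of the five-membered oxasilolane should take the exposed pseudo-equatorial methyl trans to O11 (C15, C3 face) in preference to the cis methyl lying under the cyclobutane, which sets C1.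

Step 11
Reactants: 16 4,11,15-trihydroxylongipin-5-en-9-yl 3-methylbut-2-enoate
Product: 17 11,15-dihydroxy-4-oxolongipin-5-en-9-yl 3-methylbut-2-enoate
Conditions: activated MnO2 (15 equiv), CH2Cl2, rt
Reagents that add atoms: none
Why: Activated MnO2 oxidises allylic alcohols selectively, so only the C4 carbinol should return to the enone while the saturated C11 and C15 hydroxyls remain.

Step 12
Reactants: 17 11,15-dihydroxy-4-oxolongipin-5-en-9-yl 3-methylbut-2-enoate and 18 angelic acid
Product: 20 15-angeloyloxy-11-hydroxy-4-oxolongipin-5-en-9-yl 3-methylbut-2-enoate, via mixed anhydride 19 (not isolated)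
Conditions: 18, 2,4,6-Cl3C6H2COCl, Et3N, toluene, rt; then 17, toluene, 75 °C
Reagents that add atoms: angelic acid 18, C/C=C(/C)C(=O)O; 2,4,6-trichlorobenzoyl chloride, O=C(Cl)c1c(Cl)cc(Cl)cc1Cl (aroyl group of 19 only)
Why: Yamaguchi-type esterification through the mixed anhydride without a nucleophilic amine catalyst is the established way to make angelates without Z to E isomerisation, and the primary C15 hydroxyl should react well before the C11 hydroxyl, which is secondary and flanked by the quaternary C1.

Step 13
Reactants: 20 15-angeloyloxy-11-hydroxy-4-oxolongipin-5-en-9-yl 3-methylbut-2-enoate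
Product: 21 CNP0179010.1, 11-acetoxy-15-angeloyloxy-4-oxolongipin-5-en-9-yl 3-methylbut-2-enoate
Conditions: Ac2O, pyridine, DMAP (cat.), CH2Cl2, 0 °C to rt
Reagents that add atoms: acetic anhydride, CC(=O)OC(C)=O
Why: DMAP-catalysed acetylation of the remaining hindered secondary alcohol takes place on oxygen and leaves C11 untouched, and the cold, short exposure to base should not isomerise the angelate.

Compound list
1 | (2E,6E)-farnesol | CC(C)=CCC/C(C)=C/CC/C(C)=C/CO | starting material
2 | (2E,6E)-farnesyl chloride | CC(C)=CCC/C(C)=C/CC/C(C)=C/CCl | intermediate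
3 | (2E,6E)-farnesyl diphosphate (free acid form) | CC(C)=CCC/C(C)=C/CC/C(C)=C/COP(=O)(O)OP(=O)(O)O | intermediate
4 | α-longipinene, (1R,2S,7R,8R)-2,6,6,9-tetramethyltricyclo[5.4.0.0^2,8]undec-9-ene | CC1(C)[C@@H]2[C@H]3CC=C(C)[C@@H]2[C@@]3(C)CCC1 | intermediate
5 | longipin-5-en-4-one | CC1(C)[C@@H]2[C@H]3C(=O)C=C(C)[C@@H]2[C@@]3(C)CCC1 | intermediate
6 | 11-hydroxylongipin-5-en-4-one (OH on the C7 face; the epimer serves equally) | CC1(C)[C@@H]2[C@H]3C(=O)C=C(C)[C@@H]2[C@@]3(C)CC[C@H]1O | intermediate
7 | longipin-5-ene-4,11-dione | CC1(C)[C@@H]2[C@H]3C(=O)C=C(C)[C@@H]2[C@@]3(C)CCC1=O | intermediate (not isolated)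
8 | longipina-5,9-diene-4,11-dione | CC1(C)[C@@H]2[C@H]3C(=O)C=C(C)[C@@H]2[C@@]3(C)C=CC1=O | intermediate
9 | 9-(pinacolatoboryl)longipin-5-ene-4,11-dione (boron on the C3 face) | CC1(C)[C@@H]2[C@H]3C(=O)C=C(C)[C@@H]2[C@@]3(C)[C@H](B4OC(C)(C)C(C)(C)O4)CC1=O | intermediate (not isolated)
10 | 9-hydroxylongipin-5-ene-4,11-dione (OH on the C3 face) | CC1(C)[C@@H]2[C@H]3C(=O)C=C(C)[C@@H]2[C@@]3(C)[C@H](O)CC1=O | intermediate
11 | 3-methylbut-2-enal | CC(C)=CC=O | starting material
12 | 11-hydroxy-4-oxolongipin-5-en-9-yl 3-methylbut-2-enoate (O9 on the C3 face, O11 on the C7 face) | CC1(C)[C@@H]2[C@H]3C(=O)C=C(C)[C@@H]2[C@@]3(C)[C@H](OC(=O)C=C(C)C)C[C@H]1O | intermediate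
13 | 4,11-dihydroxylongipin-5-en-9-yl 3-methylbut-2-enoate (4-OH on the side of the C8 methyl) | CC1(C)[C@@H]2[C@H]3[C@H](O)C=C(C)[C@@H]2[C@@]3(C)[C@H](OC(=O)C=C(C)C)C[C@H]1O | intermediate
14 | 4,11-bis(diethylsilyloxy)longipin-5-en-9-yl 3-methylbut-2-enoate | CC1(C)[C@@H]2[C@H]3[C@H](O[SiH](CC)CC)C=C(C)[C@@H]2[C@@]3(C)[C@H](OC(=O)C=C(C)C)C[C@H]1O[SiH](CC)CC | intermediate (not isolated)
15 | oxasilolane O11–SiEt2–C15 of 14, 4-O-diethylsilyl ether retained (C15 on the C3 face) | C4[C@]1(C)[C@@H]2[C@H]3[C@H](O[SiH](CC)CC)C=C(C)[C@@H]2[C@@]3(C)[C@H](OC(=O)C=C(C)C)C[C@H]1O[Si]4(CC)CC | intermediate (not isolated)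
16 | 4,11,15-trihydroxylongipin-5-en-9-yl 3-methylbut-2-enoate | OC[C@]1(C)[C@@H]2[C@H]3[C@H](O)C=C(C)[C@@H]2[C@@]3(C)[C@H](OC(=O)C=C(C)C)C[C@H]1O | intermediate
17 | 11,15-dihydroxy-4-oxolongipin-5-en-9-yl 3-methylbut-2-enoate | OC[C@]1(C)[C@@H]2[C@H]3C(=O)C=C(C)[C@@H]2[C@@]3(C)[C@H](OC(=O)C=C(C)C)C[C@H]1O | intermediate
18 | angelic acid, (Z)-2-methylbut-2-enoic acid | C/C=C(/C)C(=O)O | starting material
19 | (Z)-2-methylbut-2-enoic 2,4,6-trichlorobenzoic anhydride | C/C=C(/C)C(=O)OC(=O)c1c(Cl)cc(Cl)cc1Cl | intermediate (not isolated)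
20 | 15-angeloyloxy-11-hydroxy-4-oxolongipin-5-en-9-yl 3-methylbut-2-enoate | C/C=C(/C)C(=O)OC[C@]1(C)[C@@H]2[C@H]3C(=O)C=C(C)[C@@H]2[C@@]3(C)[C@H](OC(=O)C=C(C)C)C[C@H]1O | intermediate
21 | CNP0179010.1, 11-acetoxy-15-angeloyloxy-4-oxolongipin-5-en-9-yl 3-methylbut-2-enoate | C/C=C(/C)C(=O)OC[C@]1(C)[C@@H]2[C@H]3C(=O)C=C(C)[C@@H]2[C@@]3(C)[C@H](OC(=O)C=C(C)C)C[C@H]1OC(C)=O | target

Total step count: 13. Longest linear sequence: 13 steps (1 to 21); 11 and 18 enter as purchased.

Steps most likely to fail

Step 5. Hydroxylation may go to C10 (the least hindered methylene), to C9 or to a methyl group instead of C11, or run on to ketones, and no variant with useful C11 selectivity may be found. Fallback, setting out from 5 and coming back at 8: the designed isolated enzyme is replaced by a preparative whole-cell screen of hydroxylating filamentous fungi (for example Mucor plumbeus, Aspergillus niger, Beauveria bassiana), a classical way to oxidise unactivated ring positions of sesquiterpene ketones. Any C11 oxidation product is acceptable, be it 6, its C3-face epimer 11-epi-hydroxy enone F1 or the ketone 7, because the IBX treatment of step 6 converts each of them into 8.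

Step 10. Iridium hydride and Si–H species may reduce the senecioate or the alkene faster than the hindered methyl is silylated, and the idle silyl ether on O4 may engage the C8 methyl. Fallback, setting out from 6 (C7-face alcohol) and coming back at 17: the C–H silylation is moved ahead of the ester. Luche reduction of 6 should give the 4,11-diol F2; Et2SiH2/[Ir(cod)OMe]2 the bis(diethylsilyl) ether F3; [Ir(cod)OMe]2/Me4phen/norbornene the oxasilolane F4; and H2O2/KHCO3 the 4,11,15-triol F5. TBSCl/imidazole then silylates the primary hydroxyl to the 15-silyl ether F6. IBX at 80 °C oxidises both secondary alcohols to the 15-silyloxy 4,11-dione F7 and dehydrogenates it to the 15-silyloxy 5,9-diene-4,11-dione F8. The borylation and oxidation of step 7 give the C9 boronate F9 and then the 9-hydroxy diketone F10. Evans–Tishchenko reduction with 11 gives the 9-senecioate 11-alcohol F11, and HF·pyridine removes the silyl group to give 17.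

Step 8. Hemiacetal formation from the conjugated aldehyde and the hydride transfer may be slow, so that retro-aldol opening of the β-hydroxy ketone or consumption of the enal by the samarium reagent takes over. Fallback, setting out from 10 and coming back at 12: Evans–Saksena reduction with Me4NBH(OAc)3 in MeCN/AcOH at −20 °C delivers hydride from boron bound to O9 and should give the anti-9,11-diol F12. One equivalent of 3-methylbut-2-enoyl chloride with pyridine in CH2Cl2 at −20 °C then acylates the less hindered C9 hydroxyl (one flanking methyl, against the fully substituted C1 next to C11) to give 12. The regioisomer and the diester would be separated and returned to F12 by methanolysis.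

Further compounds
F1 | step 5 | 11-epi-hydroxy enone, 11-hydroxylongipin-5-en-4-one with OH on the C3 face | CC1(C)[C@@H]2[C@H]3C(=O)C=C(C)[C@@H]2[C@@]3(C)CC[C@@H]1O
F2 | step 10 | longipin-5-ene-4,11-diol | CC1(C)[C@@H]2[C@H]3[C@H](O)C=C(C)[C@@H]2[C@@]3(C)CC[C@H]1O
F3 | step 10 | 4,11-bis(diethylsilyloxy)longipin-5-ene | CC1(C)[C@@H]2[C@H]3[C@H](O[SiH](CC)CC)C=C(C)[C@@H]2[C@@]3(C)CC[C@H]1O[SiH](CC)CC
F4 | step 10 | oxasilolane O11–SiEt2–C15 of F3, 4-O-diethylsilyl ether retained | C4[C@]1(C)[C@@H]2[C@H]3[C@H](O[SiH](CC)CC)C=C(C)[C@@H]2[C@@]3(C)CC[C@H]1O[Si]4(CC)CC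
F5 | step 10 | longipin-5-ene-4,11,15-triol | OC[C@]1(C)[C@@H]2[C@H]3[C@H](O)C=C(C)[C@@H]2[C@@]3(C)CC[C@H]1O
F6 | step 10 | 15-(tert-butyldimethylsilyloxy)longipin-5-ene-4,11-diol | CC(C)(C)[Si](C)(C)OC[C@]1(C)[C@@H]2[C@H]3[C@H](O)C=C(C)[C@@H]2[C@@]3(C)CC[C@H]1O
F7 | step 10 | 15-(tert-butyldimethylsilyloxy)longipin-5-ene-4,11-dione | CC(C)(C)[Si](C)(C)OC[C@]1(C)[C@@H]2[C@H]3C(=O)C=C(C)[C@@H]2[C@@]3(C)CCC1=O
F8 | step 10 | 15-(tert-butyldimethylsilyloxy)longipina-5,9-diene-4,11-dione | CC(C)(C)[Si](C)(C)OC[C@]1(C)[C@@H]2[C@H]3C(=O)C=C(C)[C@@H]2[C@@]3(C)C=CC1=O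
F9 | step 10 | 9-(pinacolatoboryl)-15-(tert-butyldimethylsilyloxy)longipin-5-ene-4,11-dione | CC(C)(C)[Si](C)(C)OC[C@]1(C)[C@@H]2[C@H]3C(=O)C=C(C)[C@@H]2[C@@]3(C)[C@H](B4OC(C)(C)C(C)(C)O4)CC1=O
F10 | step 10 | 9-hydroxy-15-(tert-butyldimethylsilyloxy)longipin-5-ene-4,11-dione | CC(C)(C)[Si](C)(C)OC[C@]1(C)[C@@H]2[C@H]3C(=O)C=C(C)[C@@H]2[C@@]3(C)[C@H](O)CC1=O
F11 | step 10 | 11-hydroxy-4-oxo-15-(tert-butyldimethylsilyloxy)longipin-5-en-9-yl 3-methylbut-2-enoate | CC(C)(C)[Si](C)(C)OC[C@]1(C)[C@@H]2[C@H]3C(=O)C=C(C)[C@@H]2[C@@]3(C)[C@H](OC(=O)C=C(C)C)C[C@H]1O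
F12 | step 8 | anti-9,11-dihydroxylongipin-5-en-4-one (O9 on the C3 face, O11 on the C7 face) | CC1(C)[C@@H]2[C@H]3C(=O)C=C(C)[C@@H]2[C@@]3(C)[C@H](O)C[C@H]1O
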